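**Retrosynthetic overview**

- Ring A is a phloroglucinol nucleus whose three oxygens (O1 on C8a, 5-OH, 7-OH) sit on alternate carbons, i.e. a folded triketide. Its C4a–C5 bond is therefore made last, by closing an acylketene carbon (C5) onto C4a of a finished ring C (26 ⇐ acyl Meldrum's acid 22).
- 22 ⇐ acid 20 + Meldrum's acid (C6–C7); 20 ⇐ allyl ester 18. Ring C (O1–C8a) ⇐ cyclodehydration of hydroxy-diketo ester 17 ⇐ (S)-β-hydroxy Weinreb amide 13 + dianion of allyl 2-prenylacetoacetate 15 (C4–C4a).
- C2 (S) ⇐ asymmetric transfer hydrogenation of β-keto Weinreb amide 12 ⇐ aldehyde 8 + N-methoxy-N-methylacetamide (C2–C3).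
- Ring B aldehyde 8 ⇐ isovanillin by MOM protection, acetalisation and directed ortho-lithiation/prenylation at C2′.
- Ring order: B (bought) → C (step 8) → A (step 11); the single MOM group is removed last.

Key step: step 11

Abbreviations: Ar = 4-methoxy-3-(methoxymethoxy)-2-(3-methylbut-2-en-1-yl)phenyl; prenyl = 3-methylbut-2-en-1-yl.
Assumption: the prenyl-bearing carbon of 15 and 17–24 is carried as a mixture of epimers, since it becomes aromatic C8; the (S)-configuration of 13 from the (S,S)-catalyst is assigned by analogy with acetophenone and is to be confirmed (Mosher esters) before step 8.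

**Step 1**
Reactants: 1 isovanillin
Product: 2 4-methoxy-3-(methoxymethoxy)benzaldehyde
Conditions: MOMCl, iPr2NEt, CH2Cl2, 0 °C → rt
Reagents that add atoms: chloromethyl methyl ether (MOMCl), COCCl
Why: O-alkylation of the phenoxide (Williamson-type) installs a group that survives organolithium chemistry and later directs the lithiation.

**Step 2**
Reactants: 2 4-methoxy-3-(methoxymethoxy)benzaldehyde
Product: 3 4-(dimethoxymethyl)-1-methoxy-2-(methoxymethoxy)benzene
Conditions: HC(OMe)3, PPTS (cat.), MeOH, rt; Et3N quench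
Reagents that add atoms: trimethyl orthoformate, COC(OC)OC
Why: Acid-catalysed acetalisation with the orthoester as water scavenger masks the aldehyde under conditions too mild to cleave the aryl MOM ether.

**Step 3**
Reactants: 3 4-(dimethoxymethyl)-1-methoxy-2-(methoxymethoxy)benzene; 4 prenyl bromide
Product: 8 4-methoxy-3-(methoxymethoxy)-2-(3-methylbut-2-en-1-yl)benzaldehyde, via aryllithium 5 (not isolated), via arylcopper 6 (not isolated), via prenylated acetal 7 (not isolated)
Conditions: n-BuLi, THF, 0 °C; CuBr·SMe2, −78 °C; 4, −78 °C → rt; then 1 M aq. HCl/THF, rt, brief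
Reagents that add atoms: water, O
Why: Directed ortho-metalation places lithium on the carbon flanked by the OMOM and acetal groups, the arylcopper displaces bromide at the primary carbon of prenyl bromide (SN2, linear prenyl), and dilute acid on work-up hydrolyses only the dimethyl acetal.

**Step 4**
Reactants: 8 4-methoxy-3-(methoxymethoxy)-2-(3-methylbut-2-en-1-yl)benzaldehyde; 9 N-methoxy-N-methylacetamide
Product: 11 rac-3-hydroxy-N-methoxy-3-Ar-N-methylpropanamide, via lithium amide enolate 10 (not isolated)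
Conditions: LDA, 9, THF, −78 °C; then 8, −78 °C; AcOH quench
Reagents that add atoms: none
Why: Aldol addition of the lithium enolate of the Weinreb acetamide to the aldehyde forms C2–C3 without Lewis acid, which avoids a carbonyl-ene reaction of the ortho-prenyl aldehyde.

**Step 5**
Reactants: 11 rac-3-hydroxy-N-methoxy-3-Ar-N-methylpropanamide
Product: 12 N-methoxy-3-Ar-N-methyl-3-oxopropanamide
Conditions: Dess–Martin periodinane (1.2 equiv), CH2Cl2, 0 °C → rt
Reagents that add atoms: none
Why: Dess–Martin oxidation of the benzylic alcohol gives the aryl ketone without touching the trisubstituted alkene or the MOM ether.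

**Step 6**
Reactants: 12 N-methoxy-3-Ar-N-methyl-3-oxopropanamide
Product: 13 (3S)-3-hydroxy-N-methoxy-3-Ar-N-methylpropanamide
Conditions: RuCl(p-cymene)[(S,S)-TsDPEN] (1–2 mol%), HCO2H/Et3N (5:2), DMF, 30–40 °C
Reagents that add atoms: none
Why: Noyori–Ikariya asymmetric transfer hydrogenation of the aryl ketone; the aryl group should sit against the η6-arene as in acetophenone, so the (S,S)-catalyst should deliver hydride to give the (S)-carbinol (future C2), and the amide and the prenyl alkene are not reduced.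

**Step 7**
Reactants: 14 allyl acetoacetate; 4 prenyl bromide
Product: 15 prop-2-en-1-yl 2-acetyl-5-methylhex-4-enoate (racemic)
Conditions: K2CO3, acetone, reflux
Reagents that add atoms: none
Why: C-alkylation of the β-keto ester enolate by the allylic bromide puts the future C8 prenyl group in place.

**Step 8**
Reactants: 13 (3S)-3-hydroxy-N-methoxy-3-Ar-N-methylpropanamide; 15 prop-2-en-1-yl 2-acetyl-5-methylhex-4-enoate
Product: 18 prop-2-en-1-yl 2-[(2S)-2-Ar-4-oxo-3,4-dihydro-2H-pyran-6-yl]-5-methylhex-4-enoate, via dilithium dianion 16 (not isolated), via hydroxy diketo ester 17 (not isolated)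
Conditions: 15 (3 equiv), LDA (6.2 equiv), THF, −78 → 0 °C (short); 13, −78 → −20 °C; AcOH quench; crude, TsOH·H2O (5 mol%), 4 Å MS, CH2Cl2, 0 °C → rt
Reagents that add atoms: none
Why: γ-Acylation of the β-keto ester dianion by the Weinreb amide (Claisen-type; the chelated adduct is released only on quench) gives the δ-hydroxy-β-diketone, whose hydroxyl adds 6-exo-trig to the C8a ketone and loses water under acid to the 2,3-dihydropyran-4-one, the C2–O bond and hence the (S)-configuration being untouched.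

**Step 9**
Reactants: 18 prop-2-en-1-yl 2-[(2S)-2-Ar-4-oxo-3,4-dihydro-2H-pyran-6-yl]-5-methylhex-4-enoate
Product: 20 2-[(2S)-2-Ar-4-oxo-3,4-dihydro-2H-pyran-6-yl]-5-methylhex-4-enoic acid, via phenylsilyl ester 19 (not isolated)
Conditions: Pd(PPh3)4 (5 mol%), PhSiH3, CH2Cl2, 0 °C; cold pH 4 buffer work-up; used at once
Reagents that add atoms: none
Why: Tsuji–Trost-type deallylation with phenylsilane as hydride scavenger is neutral and amine-free, so the base-sensitive pyranone, the MOM ether and the prenyl groups should survive.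

**Step 10**
Reactants: 20 2-[(2S)-2-Ar-4-oxo-3,4-dihydro-2H-pyran-6-yl]-5-methylhex-4-enoic acid; 21 Meldrum's acid
Product: 22 5-{2-[(2S)-2-Ar-4-oxo-3,4-dihydro-2H-pyran-6-yl]-5-methylhex-4-enoyl}-2,2-dimethyl-1,3-dioxane-4,6-dione
Conditions: DCC, DMAP, CH2Cl2, 0 °C → rt; filtration, cold aq. KHSO4 wash; used crude
Reagents that add atoms: none
Why: Carbodiimide/DMAP C-acylation of Meldrum's acid gives the enolised acyl Meldrum's acid at or below room temperature, mild enough for the decarboxylation-prone acid.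

**Step 11**
Reactants: 22 5-{2-[(2S)-2-Ar-4-oxo-3,4-dihydro-2H-pyran-6-yl]-5-methylhex-4-enoyl}-2,2-dimethyl-1,3-dioxane-4,6-dione
Product: 26 (2S)-5,7-dihydroxy-2-Ar-8-(3-methylbut-2-en-1-yl)-2,3-dihydro-4H-chromen-4-one, via acylketene 23 (not isolated), via dienylketene enol 24 (not isolated), via cyclohexadienone 25 (not isolated)
Conditions: slow addition of 22 to dry toluene (final ca. 0.005 M), 100–110 °C, N2
Reagents that add atoms: none
Why: Proposed new method: heat should fragment the acyl Meldrum's acid (loss of acetone and CO2) to acylketene 23, O=C7–C6H=C5=O on C8, and the doubly activated C8–H enolises to dienylketene 24, in which C4a=C8a–C8=C7–C6=C5 is a triene ending in the ketene. Thermal disrotatory 6π-electrocyclisation (equally describable as attack of the nucleophilic enol-ether carbon C4a on the ketene carbon C5) then forms C4a–C5 and gives cyclohexadienone 25, and two enolisations aromatise it to the 5,7-dihydroxy ring. The closest known reaction types are the thermolysis of acyl Meldrum's acids and dioxinones to acylketenes in biomimetic polyketide aromatisations and the 6π-closure of dienylketenes to phenols (Danheiser benzannulation, Gould–Jacobs-type closures); what is new is the use of the C4a=C8a enol-ether bond of a 2,3-dihydropyran-4-one as the terminal 2π unit. Ring A closes as a six-membered carbocycle in a 6-(enolendo)-exo sense, all six carbons being already in the chain and only the C4a–C5 σ-bond being new. No stereocentre is created for good: the sp3 centre at C4a of 25 is erased by aromatisation, the two C8 epimers of 22 converge because C8 becomes aromatic, and C2 keeps its (S)-configuration because no base is present to open the O1–C2 bond by retro-oxa-Michael reaction. The step needs closure at C4a instead of ketene dimerisation, O-acylation of product phenols or hydrolysis; the tether secures this (C5 can reach only C4a through a six-membered transition state, and a hetero-[4+2] of the acylketene across C4a=C8a would need a four-membered ring), helped by slow addition into dry, dilute toluene.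

**Step 12**
Reactants: 26 (2S)-5,7-dihydroxy-2-Ar-8-(3-methylbut-2-en-1-yl)-2,3-dihydro-4H-chromen-4-one
Product: 27 (2S)-5,7-dihydroxy-2-[3-hydroxy-4-methoxy-2-(3-methylbut-2-en-1-yl)phenyl]-8-(3-methylbut-2-en-1-yl)-2,3-dihydro-4H-chromen-4-one
Conditions: HCl (ca. 1 M in MeOH), THF/MeOH, 0 °C → rt, stopped at full conversion
Reagents that add atoms: none
Why: Acid-catalysed acetal exchange removes the only MOM group; dilute acid at or below room temperature is chosen because stronger acid would add the 7- or 3′-hydroxyl to the neighbouring prenyl group, and C2 is not epimerised under acid.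

**Compound list**

1 | isovanillin | COc1ccc(C=O)cc1O | starting material
2 | 4-methoxy-3-(methoxymethoxy)benzaldehyde | COCOc1cc(C=O)ccc1OC | intermediate
3 | 4-(dimethoxymethyl)-1-methoxy-2-(methoxymethoxy)benzene | COCOc1cc(C(OC)OC)ccc1OC | intermediate
4 | prenyl bromide (1-bromo-3-methylbut-2-ene) | CC(C)=CCBr | starting material
5 | [6-(dimethoxymethyl)-3-methoxy-2-(methoxymethoxy)phenyl]lithium | COCOc1c([Li])c(C(OC)OC)ccc1OC | intermediate
6 | [6-(dimethoxymethyl)-3-methoxy-2-(methoxymethoxy)phenyl]copper(I) | COCOc1c([Cu])c(C(OC)OC)ccc1OC | intermediate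
7 | 1-(dimethoxymethyl)-4-methoxy-3-(methoxymethoxy)-2-(3-methylbut-2-en-1-yl)benzene | COCOc1c(CC=C(C)C)c(C(OC)OC)ccc1OC | intermediate
8 | 4-methoxy-3-(methoxymethoxy)-2-(3-methylbut-2-en-1-yl)benzaldehyde | COCOc1c(CC=C(C)C)c(C=O)ccc1OC | intermediate
9 | N-methoxy-N-methylacetamide | CC(=O)N(C)OC | starting material
10 | lithium 1-[methoxy(methyl)amino]ethen-1-olate | C=C(O[Li])N(C)OC | intermediate
11 | rac-3-hydroxy-N-methoxy-3-Ar-N-methylpropanamide | CON(C)C(=O)CC(O)c1ccc(OC)c(OCOC)c1CC=C(C)C | intermediate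
12 | N-methoxy-3-Ar-N-methyl-3-oxopropanamide | CON(C)C(=O)CC(=O)c1ccc(OC)c(OCOC)c1CC=C(C)C | intermediate
13 | (3S)-3-hydroxy-N-methoxy-3-Ar-N-methylpropanamide | CON(C)C(=O)C[C@H](O)c1ccc(OC)c(OCOC)c1CC=C(C)C | intermediate
14 | allyl acetoacetate (prop-2-en-1-yl 3-oxobutanoate) | CC(=O)CC(=O)OCC=C | starting material
15 | prop-2-en-1-yl 2-acetyl-5-methylhex-4-enoate (racemic) | CC(=O)C(CC=C(C)C)C(=O)OCC=C | intermediate
16 | dilithium dianion of 15 (ester enolate and terminal ketone enolate) | C=C(O[Li])C(CC=C(C)C)=C(O[Li])OCC=C | intermediate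
17 | prop-2-en-1-yl (7S)-7-hydroxy-7-Ar-2-(3-methylbut-2-en-1-yl)-3,5-dioxoheptanoate (both C2 epimers; in equilibrium with enol and hemiketal forms) | C=CCOC(=O)C(CC=C(C)C)C(=O)CC(=O)C[C@H](O)c1ccc(OC)c(OCOC)c1CC=C(C)C | intermediate
18 | prop-2-en-1-yl 2-[(2S)-2-Ar-4-oxo-3,4-dihydro-2H-pyran-6-yl]-5-methylhex-4-enoate (both side-chain epimers) | C=CCOC(=O)C(CC=C(C)C)C1=CC(=O)C[C@@H](c2ccc(OC)c(OCOC)c2CC=C(C)C)O1 | intermediate
19 | phenylsilyl 2-[(2S)-2-Ar-4-oxo-3,4-dihydro-2H-pyran-6-yl]-5-methylhex-4-enoate | O=C(O[SiH2]c1ccccc1)C(CC=C(C)C)C1=CC(=O)C[C@@H](c2ccc(OC)c(OCOC)c2CC=C(C)C)O1 | intermediate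
20 | 2-[(2S)-2-Ar-4-oxo-3,4-dihydro-2H-pyran-6-yl]-5-methylhex-4-enoic acid (both side-chain epimers) | OC(=O)C(CC=C(C)C)C1=CC(=O)C[C@@H](c2ccc(OC)c(OCOC)c2CC=C(C)C)O1 | intermediate
21 | Meldrum's acid (2,2-dimethyl-1,3-dioxane-4,6-dione) | CC1(C)OC(=O)CC(=O)O1 | starting material
22 | 5-{2-[(2S)-2-Ar-4-oxo-3,4-dihydro-2H-pyran-6-yl]-5-methylhex-4-enoyl}-2,2-dimethyl-1,3-dioxane-4,6-dione (both side-chain epimers; enolised) | CC1(C)OC(=O)C(C(=O)C(CC=C(C)C)C2=CC(=O)C[C@@H](c3ccc(OC)c(OCOC)c3CC=C(C)C)O2)C(=O)O1 | intermediate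
23 | acylketene: 4-[(2S)-2-Ar-4-oxo-3,4-dihydro-2H-pyran-6-yl]-7-methylocta-1,6-diene-1,3-dione | O=C=CC(=O)C(CC=C(C)C)C1=CC(=O)C[C@@H](c2ccc(OC)c(OCOC)c2CC=C(C)C)O1 | intermediate
24 | dienylketene enol of 23 (C7 enol toward C8, C6 and C8a cis) | O=C=C/C(O)=C(CC=C(C)C)\C1=CC(=O)C[C@@H](c2ccc(OC)c(OCOC)c2CC=C(C)C)O1 | intermediate
25 | (2S)-2-Ar-7-hydroxy-8-(3-methylbut-2-en-1-yl)-2,3-dihydro-4H-chromene-4,5(4aH)-dione (C4a unassigned) | O=C1C=C(O)C(CC=C(C)C)=C2O[C@H](c3ccc(OC)c(OCOC)c3CC=C(C)C)CC(=O)C12 | intermediate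
26 | (2S)-5,7-dihydroxy-2-Ar-8-(3-methylbut-2-en-1-yl)-2,3-dihydro-4H-chromen-4-one (3′-O-MOM ether of the target) | COc1ccc([C@@H]2CC(=O)c3c(O)cc(O)c(CC=C(C)C)c3O2)c(CC=C(C)C)c1OCOC | intermediate
27 | (2S)-5,7-dihydroxy-2-[3-hydroxy-4-methoxy-2-(3-methylbut-2-en-1-yl)phenyl]-8-(3-methylbut-2-en-1-yl)-2,3-dihydro-4H-chromen-4-one | COc1ccc([C@@H]2CC(=O)c3c(O)cc(O)c(CC=C(C)C)c3O2)c(CC=C(C)C)c1O | target

**Step count**

Total steps: 12. Longest linear sequence: 11 (steps 1–6 and 8–12; step 7 is a one-step side branch).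

**Steps most likely to fail, with fallbacks**

Step 11 (proposed new method). The acylketene may be consumed by dimerisation, by acylation of the 7-hydroxyl of product already formed, or by traces of water (followed by decarboxylation) before C4a closes on C5. The fallback uses known chalcone chemistry, sets out from aldehyde 8 and comes back at target 27. Commercial 2′,4′,6′-trihydroxyacetophenone is C-prenylated with prenyl bromide 4 (DBU, THF) to 2,4,6-trihydroxy-3-prenylacetophenone F1. The 4- and 6-hydroxyls are protected (MOMCl, iPr2NEt) to give 2-hydroxy-4,6-bis(methoxymethoxy)-3-prenylacetophenone F2; the hindered, chelated hydroxyl between acetyl and prenyl should stay free, and any regioisomer would be removed. Claisen–Schmidt condensation of F2 with 8 (KOH, EtOH) should give the 2′-hydroxychalcone F3. NaOAc in refluxing EtOH closes F3 by oxa-Michael addition through its only free hydroxyl to the racemic tris-MOM 8-prenylflavanone F4. Methanolic HCl gives the racemic flavanone F5, and preparative chiral-phase HPLC separates the (S)-enantiomer 27.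

Step 8. Slow acylation of the hindered, α-branched dianion could let retro-aldol cleavage of the lithium aldolate (loss of material and of enantiopurity) or Carroll rearrangement of the allyl ester dianion compete, and at the acid stage the p-methoxybenzylic C2–O bond may ionise. The fallback sets out from 13 and comes back at 18. The hydroxyl is silylated (TESCl, imidazole) to the triethylsilyl ether F6. F6 is acylated with the unbranched dianion of allyl acetoacetate 14 (LDA, THF, −78 °C) to the silyloxy diketo ester F7. Buffered HF·pyridine in THF removes the silyl group and effects cyclodehydration to the pyranone acetate F8. The doubly activated methylene of F8 is then alkylated with prenyl bromide 4 (K2CO3, acetone, rt) to give 18.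

Step 9. The vinylogous β-keto acid may decarboxylate during deallylation or before it is coupled. The fallback avoids the free acid and Meldrum's acid by carrying the ketene as a dioxinone; it sets out from 13 and comes back at acylketene 23. Commercial 2,2,6-trimethyl-4H-1,3-dioxin-4-one is acetylated at its methyl group (LDA, then N-acetylimidazole) to 2,2-dimethyl-6-(2-oxopropyl)-4H-1,3-dioxin-4-one F9. F9 is prenylated at the activated methylene (4, K2CO3, acetone) to the keto-dioxinone F10. The dianion of F10 (LDA, 2 equiv) is acylated at its methyl group by 13 to the hydroxy diketo-dioxinone F11. Catalytic TsOH cyclodehydrates F11 to the pyranone-dioxinone F12. Heating F12 in dry, dilute toluene at 100–110 °C expels acetone by retro-[4+2] reaction and releases 23, which continues to 26 as in step 11.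

**Further compounds**

F1 | step 11 | 1-[2,4,6-trihydroxy-3-(3-methylbut-2-en-1-yl)phenyl]ethanone | CC(=O)c1c(O)cc(O)c(CC=C(C)C)c1O
F2 | step 11 | 1-[2-hydroxy-4,6-bis(methoxymethoxy)-3-(3-methylbut-2-en-1-yl)phenyl]ethanone | CC(=O)c1c(OCOC)cc(OCOC)c(CC=C(C)C)c1O
F3 | step 11 | (E)-1-[2-hydroxy-4,6-bis(methoxymethoxy)-3-(3-methylbut-2-en-1-yl)phenyl]-3-Ar-prop-2-en-1-one | COCOc1cc(OCOC)c(CC=C(C)C)c(O)c1C(=O)/C=C/c1ccc(OC)c(OCOC)c1CC=C(C)C
F4 | step 11 | rac-5,7-bis(methoxymethoxy)-2-Ar-8-(3-methylbut-2-en-1-yl)-2,3-dihydro-4H-chromen-4-one | COCOc1cc(OCOC)c2c(c1CC=C(C)C)OC(c1ccc(OC)c(OCOC)c1CC=C(C)C)CC2=O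
F5 | step 11 | rac-5,7-dihydroxy-2-[3-hydroxy-4-methoxy-2-(3-methylbut-2-en-1-yl)phenyl]-8-(3-methylbut-2-en-1-yl)-2,3-dihydro-4H-chromen-4-one | COc1ccc(C2CC(=O)c3c(O)cc(O)c(CC=C(C)C)c3O2)c(CC=C(C)C)c1O
F6 | step 8 | (3S)-N-methoxy-3-Ar-N-methyl-3-(triethylsilyloxy)propanamide | CON(C)C(=O)C[C@H](O[Si](CC)(CC)CC)c1ccc(OC)c(OCOC)c1CC=C(C)C
F7 | step 8 | prop-2-en-1-yl (7S)-7-Ar-3,5-dioxo-7-(triethylsilyloxy)heptanoate | C=CCOC(=O)CC(=O)CC(=O)C[C@H](O[Si](CC)(CC)CC)c1ccc(OC)c(OCOC)c1CC=C(C)C
F8 | step 8 | prop-2-en-1-yl 2-[(2S)-2-Ar-4-oxo-3,4-dihydro-2H-pyran-6-yl]acetate | C=CCOC(=O)CC1=CC(=O)C[C@@H](c2ccc(OC)c(OCOC)c2CC=C(C)C)O1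
F9 | step 9 | 2,2-dimethyl-6-(2-oxopropyl)-4H-1,3-dioxin-4-one | CC(=O)CC1=CC(=O)OC(C)(C)O1
F10 | step 9 | 2,2-dimethyl-6-(6-methyl-2-oxohept-5-en-3-yl)-4H-1,3-dioxin-4-one (racemic) | CC(=O)C(CC=C(C)C)C1=CC(=O)OC(C)(C)O1
F11 | step 9 | 6-[(8S)-8-hydroxy-8-Ar-2-methyl-4,6-dioxooct... chain: 2,2-dimethyl-6-[(7S)-7-hydroxy-7-Ar-1-(3-methylbut-2-en-1-yl)-2,4-dioxoheptyl]-4H-1,3-dioxin-4-one | CC1(C)OC(=O)C=C(C(CC=C(C)C)C(=O)CC(=O)C[C@H](O)c2ccc(OC)c(OCOC)c2CC=C(C)C)O1
F12 | step 9 | 2,2-dimethyl-6-{1-[(2S)-2-Ar-4-oxo-3,4-dihydro-2H-pyran-6-yl]-4-methylpent-3-en-1-yl}-4H-1,3-dioxin-4-one | CC1(C)OC(=O)C=C(C(CC=C(C)C)C2=CC(=O)C[C@@H](c3ccc(OC)c(OCOC)c3CC=C(C)C)O2)O1
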